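**Plan**
- Cuts, in retrosynthetic order:
  - the eight O–CH3 bonds;
  - the two C–H bonds of the CH2–CH(aryl) unit of the seven-membered ring;
  - the bond from the CH(2,4-dihydroxyphenyl) carbon to the ortho carbon of the resorcinol ring fused to that ring;
  - the central-ring–alkyne bond;
  - C2–C3 of each dihydrofuran.
- Enabling feature: the third cut leaves a 2,3,5,6-tetrahydrobenzo[1,2-b:5,4-b']difuran with a twofold axis through C4 and C8. The diarylalkyne on C4 lies on this axis. The 3,5-dioxyphenyl rings on C3 and C5 are homotopic, and each has two equivalent ortho carbons.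
- Forward order: the central ring is diaroylated, both dihydrofurans close in one operation, the alkyne arm is attached, the seven-membered ring closes, the alkene is saturated, and the phenols are released.
- Stereochemistry: C3/C5 come from a chiral dirhodium carbene C–H insertion run twice. C2/C6 come from acid equilibration to trans. The last centre comes from an iridium–PHOX hydrogenation, with the new C–H cis to the C–H of the seven-ring methine.

Key step: step 8

Assumption: the senses of induction of Rh2(R-PTAD)4 (3R,5R) and of the (R)-PHOX ligand (S at the last centre, from the quadrant picture for (E)-1,2-diarylpropenes) are assigned by analogy; if either proves opposite, the equally available mirror-image catalyst is taken.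

**Step 1**
Reactants: 1 1-bromo-3,5-dimethoxybenzene; 2 3,5-dimethoxybenzoyl chloride (2.4 equiv)
Product: 3 (2-bromo-4,6-dimethoxybenzene-1,3-diyl)bis[(3,5-dimethoxyphenyl)methanone]
Conditions: AlCl3 (3 equiv), CH2Cl2, 0 → 40 °C
Reagents that add atoms: none
Why: Twofold Friedel–Crafts aroylation at the two carbons flanking bromine, each para to one methoxy group and ortho to the other (the pattern known from 4,6-diaroylresorcinol ethers), with the first aroyl group meta to the second site and twisted out of conjugation, and with any material that loses an ortho methyl group converging in step 2.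

**Step 2**
Reactants: 3 diketone
Product: 4 (2-bromo-4,6-dihydroxybenzene-1,3-diyl)bis[(3,5-dimethoxyphenyl)methanone]
Conditions: BCl3 (3 equiv), CH2Cl2, −78 → 0 °C; H2O
Reagents that add atoms: none
Why: Chelation-directed ether cleavage, in which boron bound to each ketone oxygen removes only the methyl group ortho to it through a six-membered chelate and leaves the four non-chelating methoxy groups intact.

**Step 3**
Reactants: 4 bis(ortho-hydroxy ketone)
Product: 5 5-bromo-4,6-bis[(3,5-dimethoxyphenyl)(hydrazinylidene)methyl]benzene-1,3-diol (C=N geometry immaterial)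
Conditions: N2H4·H2O (20 equiv), AcOH (cat.), EtOH, 80 °C
Reagents that add atoms: hydrazine, NN
Why: Hydrazone condensation is run while the phenols are free, because the O–H···O=C hydrogen bond holds each carbonyl in the plane of the central ring where bromine and oxygen do not shield its faces, and the resulting O–H···N bond turns NH2 away from C–Br so that indazole closure is not expected.

**Step 4**
Reactants: 5 bis(hydrazone); 6 4-methoxybenzyl bromide (2.1 equiv)
Product: 7 bis(4-methoxybenzyl) ether of 5
Conditions: Cs2CO3, DMF, 0 °C → rt
Reagents that add atoms: none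
Why: Williamson etherification, in which the caesium phenoxides are far better nucleophiles than the conjugated hydrazone NH2 groups, so two equivalents of the benzylic bromide should go to oxygen.

**Step 5**
Reactants: 7 bis(hydrazone) bis(ether)
Product: 9 (2S,3R,5R,6S)-4-bromo-3,5-bis(3,5-dimethoxyphenyl)-2,6-bis(4-methoxyphenyl)-2,3,5,6-tetrahydrobenzo[1,2-b:5,4-b']difuran (both rings cis), via bis(diazoalkane) 8 (not isolated)
Conditions: MnO2 (10 equiv), CH2Cl2, rt, filter; Rh2(R-PTAD)4 (2 mol %), CH2Cl2, 0 °C
Reagents that add atoms: none
Why: MnO2 dehydrogenates both hydrazones and the chiral dirhodium tetracarboxylate converts each diaryldiazomethane into a donor/donor carbene that undergoes 1,5 C–H insertion into the neighbouring O–CH2Ar group, a reaction known to give cis-2,3-diaryl-2,3-dihydrobenzofurans with high enantiocontrol, so the catalyst sets C3 and C5 (both R), C2 and C6 follow as cis (both S), and the second insertion diverts most of the minor-sense material into a separable meso isomer.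

**Step 6**
Reactants: 9 cis,cis-bromide
Product: 10 (2R,3R,5R,6R)-4-bromo-3,5-bis(3,5-dimethoxyphenyl)-2,6-bis(4-methoxyphenyl)-2,3,5,6-tetrahydrobenzo[1,2-b:5,4-b']difuran (both rings trans, C2-symmetric)
Conditions: TFA (10 equiv), CH2Cl2, 0 °C → rt
Reagents that add atoms: none
Why: Acid-mediated epimerisation known for cis-2-(4-oxyaryl)-3-aryldihydrobenzofurans, in which reversible ionisation of O–C2 to the 4-methoxybenzyl cation and reclosure place each 4-methoxyphenyl group trans to its neighbour (C2 and C6 become R) under thermodynamic control by the untouched C3/C5 centres.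

**Step 7**
Reactants: 10 trans,trans-bromide; 11 1-ethynyl-2,4-dimethoxybenzene
Product: 12 (2R,3R,5R,6R)-4-[(2,4-dimethoxyphenyl)ethynyl]-3,5-bis(3,5-dimethoxyphenyl)-2,6-bis(4-methoxyphenyl)-2,3,5,6-tetrahydrobenzo[1,2-b:5,4-b']difuran
Conditions: PdCl2(MeCN)2 (5 mol %), XPhos (15 mol %), Cs2CO3, MeCN–dioxane, 90 °C
Reagents that add atoms: none
Why: Copper-free Sonogashira coupling with a bulky biarylphosphine on zerovalent palladium, the established answer to di-ortho-substituted aryl bromides, which also avoids oxidative dimerisation of the electron-rich alkyne.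

**Step 8**
Reactants: 12 C2-symmetric diarylalkyne
Product: 13 cycloheptene (didehydro-target octamethyl ether): the alkyne carbon bearing the 2,4-dimethoxyphenyl group is now bonded to an ortho carbon of the aryl ring on C5, the other alkyne carbon is the ring =CH, and both dihydrofurans remain trans (four centres R)
Conditions: HNTf2 (10 mol %), dry CH2Cl2 (0.01 M), −20 °C → rt
Reagents that add atoms: none
Why: The acid protonates the alkyne carbon bound to C4, because only then does the charge fall on the carbon carrying the 2,4-dimethoxyphenyl donor (a linear vinyl cation with allenyl-oxocarbenium character), whereas the oxygens of the central ring are meta to C4 and cannot support the other cation. An ortho carbon of the adjacent 3,5-dimethoxyphenyl ring (para to one methoxy group, ortho to the other, and within van der Waals contact in models) attacks in Friedel–Crafts fashion and loss of the arenium proton returns the catalyst, which is a 7-endo-dig closure, the 6-exo-dig mode being switched off by the same polarisation. The closest known reactions are the acid-induced endo cyclisations of (4-alkoxyphenyl)ethynyl biaryls and the acid-promoted 7-endo-dig closures of ortho-alkynyl diarylmethanes to dibenzocycloheptenes, the proton counterparts of gold- and platinum-catalysed hydroarylation. A proton is chosen over a ligated metal cation because the electrophile must end up anti to the attacking ring, exactly where the twofold axis places the spectator aryl ring, a pocket that admits H but not a phosphine–gold fragment; in addition the ortho methoxy group of the alkyne aryl finds no electrophilic carbon within reach, so no benzofuran can form. No stereocentre is created, C3 and C5 are untouched, and C2 and C6 already sit at their acid-equilibrium trans configuration. No site selection is needed, since the axis and aryl rotation make all four possible attacks identical; the selectivity that is needed is arene attack over 1,5-hydride transfer from C3–H/C5–H, which the much higher π-nucleophilicity of the dimethoxyarene and its better overlap with the empty orbital should secure.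

**Step 9**
Reactants: 13 cycloheptene
Product: 14 target octamethyl ether (new CH(2,4-dimethoxyphenyl) centre S, its H cis to the H of the seven-ring methine)
Conditions: [Ir(cod)((R)-tBu-PHOX)]BArF (5 mol %), H2 (50 bar), CH2Cl2, rt
Reagents that add atoms: none
Why: Iridium–N,P-catalysed asymmetric hydrogenation of an unfunctionalised trisubstituted aryl alkene, in which syn delivery of H2 to the face carrying the seven-ring methine C–H gives the S centre, the face being chosen by the ligand because the =CH end still lies on the former twofold axis and sees near-equivalent surroundings on both sides, while this catalyst class leaves benzylic C–O bonds alone.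

**Step 10**
Reactants: 14 octamethyl ether
Product: 15 target, CNP0154047.2
Conditions: BBr3 (24 equiv), CH2Cl2, −78 °C → rt; H2O
Reagents that add atoms: none
Why: Exhaustive aryl methyl ether cleavage with BBr3, the customary last step for permethylated oligostilbenes, applied when the dihydrofurans are at their thermodynamic trans configuration and no alkene remains to be protonated.

**Compound list**

| No. | Name | SMILES | Role |
|---|---|---|---|
| 1 | 1-bromo-3,5-dimethoxybenzene | COc1cc(Br)cc(OC)c1 | starting material |
| 2 | 3,5-dimethoxybenzoyl chloride | COc1cc(cc(OC)c1)C(Cl)=O | starting material |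
| 3 | (2-bromo-4,6-dimethoxybenzene-1,3-diyl)bis[(3,5-dimethoxyphenyl)methanone] | COc1cc(OC)c(C(=O)c2cc(OC)cc(OC)c2)c(Br)c1C(=O)c1cc(OC)cc(OC)c1 | intermediate |
| 4 | (2-bromo-4,6-dihydroxybenzene-1,3-diyl)bis[(3,5-dimethoxyphenyl)methanone] | Oc1cc(O)c(C(=O)c2cc(OC)cc(OC)c2)c(Br)c1C(=O)c1cc(OC)cc(OC)c1 | intermediate |
| 5 | bis(hydrazone) of 4 | Oc1cc(O)c(C(=NN)c2cc(OC)cc(OC)c2)c(Br)c1C(=NN)c1cc(OC)cc(OC)c1 | intermediate |
| 6 | 4-methoxybenzyl bromide | COc1ccc(CBr)cc1 | starting material |
| 7 | bis(4-methoxybenzyl) ether of 5 | COc1ccc(COc2cc(OCc3ccc(OC)cc3)c(C(=NN)c3cc(OC)cc(OC)c3)c(Br)c2C(=NN)c2cc(OC)cc(OC)c2)cc1 | intermediate |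
| 8 | bis(diazoalkane) | COc1ccc(COc2cc(OCc3ccc(OC)cc3)c(C(=[N+]=[N-])c3cc(OC)cc(OC)c3)c(Br)c2C(=[N+]=[N-])c2cc(OC)cc(OC)c2)cc1 | intermediate |
| 9 | (2S,3R,5R,6S)-cis,cis-bromide | COc1ccc([C@H]2Oc3cc4c(c(Br)c3[C@H]2c2cc(OC)cc(OC)c2)[C@@H](c2cc(OC)cc(OC)c2)[C@@H](c2ccc(OC)cc2)O4)cc1 | intermediate |
| 10 | (2R,3R,5R,6R)-trans,trans-bromide | COc1ccc([C@@H]2Oc3cc4c(c(Br)c3[C@H]2c2cc(OC)cc(OC)c2)[C@@H](c2cc(OC)cc(OC)c2)[C@H](c2ccc(OC)cc2)O4)cc1 | intermediate |
| 11 | 1-ethynyl-2,4-dimethoxybenzene | COc1ccc(C#C)c(OC)c1 | starting material |
| 12 | C2-symmetric diarylalkyne | COc1ccc([C@@H]2Oc3cc4c(c(C#Cc5ccc(OC)cc5OC)c3[C@H]2c2cc(OC)cc(OC)c2)[C@@H](c2cc(OC)cc(OC)c2)[C@H](c2ccc(OC)cc2)O4)cc1 | intermediate |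
| 13 | cycloheptene (didehydro-target octamethyl ether) | COc1ccc([C@@H]2Oc3cc4c5c(c3[C@H]2c2cc(OC)cc(OC)c2)C=C(c2ccc(OC)cc2OC)c2c(OC)cc(OC)cc2[C@H]5[C@H](c2ccc(OC)cc2)O4)cc1 | intermediate |
| 14 | target octamethyl ether | COc1ccc([C@@H]2Oc3cc4c5c(c3[C@H]2c2cc(OC)cc(OC)c2)C[C@@H](c2ccc(OC)cc2OC)c2c(OC)cc(OC)cc2[C@H]5[C@H](c2ccc(OC)cc2)O4)cc1 | intermediate |
| 15 | CNP0154047.2 | Oc1ccc([C@@H]2Oc3cc4c5c(c3[C@H]2c2cc(O)cc(O)c2)C[C@@H](c2ccc(O)cc2O)c2c(O)cc(O)cc2[C@H]5[C@H](c2ccc(O)cc2)O4)cc1 | target |

Total step count: 10. Longest linear sequence: 10 (1 → 15).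

**Steps most likely to fail**

1. **Step 9.**
   - What may go wrong: the crowded triaryl alkene may not turn over. Alternatively, hydrogen may be delivered to the opposite face. The seven-membered ring is a boat locked by the dihydrofuran fusion, and its methine H leans over the wanted face, while the other face is flanked only by a methoxy oxygen. That outcome would place the aryl group on the methine-H side.
   - Fallback (sets out from 13, returns at 15): the reduction is moved behind the deprotection. BBr3 at low temperature converts 13 into the didehydro octaphenol F1.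
   - In F1 the 2-hydroxy group of the pendant aryl ring can hydrogen-bond to the hydroxy group ortho to the ring junction. This holds both oxygens over the unwanted face. Heterogeneous hydrogenation (Pd/C, H2, MeOH) should then meet the other face and give 15 directly.

2. **Step 8.**
   - What may go wrong: the vinyl cation may be diverted by hydride transfer from a neighbouring methine. This is an internal redox that ends in aromatisation of one dihydrofuran. Capture by adventitious water is a second possibility.
   - Fallback (sets out from 12, returns at 13): the electrophile is changed from a vinyl cation to a carbonyl carbon. Hydration with Ph3PAuNTf2 (monovalent gold) in aqueous dioxane is sterically feasible. Gold and water can occupy the two open quadrants beside C3–H and C5–H, which lie anti to one another. It should give the 2-aryl-1-(2,4-dimethoxyphenyl)ethanone F2.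
   - Cyclodehydration of F2 with P2O5 in MsOH proceeds by intramolecular arene addition to the activated ketone followed by loss of water. It forms the same aryl–carbon bond and the same ring.

3. **Step 5.**
   - What may go wrong: the carbene carbon is flanked by bromine, so insertion may be slow, azine formation may compete, or cis and enantio control may erode.
   - Fallback (sets out from 4, returns at 10): carbene chemistry is replaced by ortho-quinone-methide chemistry. There the reacting carbon is trigonal and is attacked perpendicular to the ring plane, away from bromine.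
   - NaBH4 gives the bis(benzhydrol) F3. 4-Methylbenzenesulfinic acid replaces both benzylic hydroxy groups to give the bis(sulfone) F4.
   - With Cs2CO3, F4 releases its two quinone methides in turn. Each is trapped by the ylide of (4-methoxybenzyl)dimethylsulfonium bromide F5 (from 6 and Me2S) in a trans-selective [4+1] annulation.
   - Chromatography removes the meso isomer F6. HPLC on a chiral phase separates 10 from its enantiomer F7, at the cost of most of the material.

**Further compounds**
F1 | step 9 | didehydro octaphenol | Oc1ccc([C@@H]2Oc3cc4c5c(c3[C@H]2c2cc(O)cc(O)c2)C=C(c2ccc(O)cc2O)c2c(O)cc(O)cc2[C@H]5[C@H](c2ccc(O)cc2)O4)cc1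
F2 | step 8 | 2-[(2R,3R,5R,6R)-3,5-bis(3,5-dimethoxyphenyl)-2,6-bis(4-methoxyphenyl)-2,3,5,6-tetrahydrobenzo[1,2-b:5,4-b']difuran-4-yl]-1-(2,4-dimethoxyphenyl)ethanone | COc1ccc([C@@H]2Oc3cc4c(c(CC(=O)c5ccc(OC)cc5OC)c3[C@H]2c2cc(OC)cc(OC)c2)[C@@H](c2cc(OC)cc(OC)c2)[C@H](c2ccc(OC)cc2)O4)cc1
F3 | step 5 | 5-bromo-4,6-bis[(3,5-dimethoxyphenyl)(hydroxy)methyl]benzene-1,3-diol (diastereomer mixture) | Oc1cc(O)c(C(O)c2cc(OC)cc(OC)c2)c(Br)c1C(O)c1cc(OC)cc(OC)c1
F4 | step 5 | 5-bromo-4,6-bis[(3,5-dimethoxyphenyl)(4-methylbenzenesulfonyl)methyl]benzene-1,3-diol (diastereomer mixture) | Oc1cc(O)c(C(c2cc(OC)cc(OC)c2)S(=O)(=O)c2ccc(C)cc2)c(Br)c1C(c1cc(OC)cc(OC)c1)S(=O)(=O)c1ccc(C)cc1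
F5 | step 5 | (4-methoxybenzyl)dimethylsulfonium bromide | C[S+](C)Cc1ccc(OC)cc1.[Br-]
F6 | step 5 | (2R,3R,5S,6S)-meso trans,trans-bromide | COc1ccc([C@@H]2Oc3cc4c(c(Br)c3[C@H]2c2cc(OC)cc(OC)c2)[C@H](c2cc(OC)cc(OC)c2)[C@@H](c2ccc(OC)cc2)O4)cc1
F7 | step 5 | (2S,3S,5S,6S)-trans,trans-bromide (enantiomer of 10) | COc1ccc([C@H]2Oc3cc4c(c(Br)c3[C@@H]2c2cc(OC)cc(OC)c2)[C@H](c2cc(OC)cc(OC)c2)[C@@H](c2ccc(OC)cc2)O4)cc1
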